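**Plan**
Ring A is numbered C1 (methyl), C2 (alkynyl), C3 (bearing C7) and C4 (ring B). The retrosynthesis opens the quinone methide to the tetra-O-methyl triarylcarbinol 21, then cuts the two C7–aryl bonds back to the aldehyde 16, then cuts C2–C(sp) and C4–C(ring B).
The last two cuts rest on one feature: C3 carries the carboxyl-level carbon C7 and lies between C2 and C4, so a single oxazoline at C7 can activate both ortho positions for substitution.
Forward: oxazoline 8 is made from 3-fluoro-4-methylanisole (steps 1–3), the alkyne and then ring B are joined to it in one pot (step 4), the oxazoline is unmasked to the aldehyde (step 5), two aryl groups are added to C7 with an oxidation between (steps 6–8), and demethylation with loss of water ends the route (step 9).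
All carbocycles are bought; the only ring made is the auxiliary oxazoline (step 3), which is opened again in step 5.
The target has no stereocentre and its C7=C bond is not stereogenic; the aminal centre of 15 and the carbinol centre of 17 are racemic and are erased.

Key step: step 4

Remark: 4-methoxyphenylmagnesium bromide 10 is taken as the commercial THF solution; all organometallic steps are run under argon in dry solvent.

**Route**

Step 1
Reactants: 1 3-fluoro-4-methylanisole
Product: 3 2-fluoro-6-methoxy-3-methylbenzoic acid, via 2-fluoro-6-methoxy-3-methylphenyllithium 2 (not isolated)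
Conditions: n-BuLi, THF, −78 °C; CO2, −78 °C → rt; aq. HCl
Reagents that add atoms: carbon dioxide, O=C=O
Why: Directed ortho-metalation should take place at the ring position between fluorine and methoxy, the most acidic site and the only one flanked by two coordinating groups, and the aryllithium is carboxylated at −78 °C before it can lose LiF to an aryne.

Step 2
Reactants: 3 2-fluoro-6-methoxy-3-methylbenzoic acid; 4 2-amino-2-methylpropan-1-ol
Product: 6 2-fluoro-N-(1-hydroxy-2-methylpropan-2-yl)-6-methoxy-3-methylbenzamide, via 2-fluoro-6-methoxy-3-methylbenzoyl chloride 5 (not isolated)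
Conditions: (COCl)2, cat. DMF, CH2Cl2, 0 °C → rt; then 4, Et3N, CH2Cl2, 0 °C → rt
Reagents that add atoms: none
Why: Acid chloride formation followed by Schotten–Baumann-type N-acylation should be selective because the amine of 4 is far more nucleophilic than its hindered primary alcohol.

Step 3
Reactants: 6 2-fluoro-N-(1-hydroxy-2-methylpropan-2-yl)-6-methoxy-3-methylbenzamide
Product: 8 2-(2-fluoro-6-methoxy-3-methylphenyl)-4,4-dimethyl-4,5-dihydrooxazole, via oxazolinium chloride 7 (not isolated)
Conditions: SOCl2, CH2Cl2, 0 °C → rt; then aq. NaOH, 0 °C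
Reagents that add atoms: none
Why: Cyclodehydration of a β-hydroxy amide, in which the chlorosulfite made with SOCl2 is displaced by the amide oxygen in a 5-exo-tet closure, is the standard preparation of 2-aryl-4,4-dimethyloxazolines.

Step 4
Reactants: 8 2-(2-fluoro-6-methoxy-3-methylphenyl)-4,4-dimethyl-4,5-dihydrooxazole; 9 4-ethynylanisole; 10 4-methoxyphenylmagnesium bromide
Product: 13 2-{6-(4-methoxyphenyl)-2-[(4-methoxyphenyl)ethynyl]-3-methylphenyl}-4,4-dimethyl-4,5-dihydrooxazole, via lithium (4-methoxyphenyl)acetylide 11 (not isolated), via 2-alkynyl-6-methoxyphenyl oxazoline 12 (not isolated)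
Conditions: 9 (1.25 equiv), n-BuLi (1.2 equiv), THF, −78 → 0 °C; 8, 0 → 60 °C; then 10 (3 equiv), THF, rt → 65 °C; H2O
Reagents that add atoms: none
Why: Proposed new method: the lithium of acetylide 11 should be held by the oxazoline nitrogen and the fluorine of 8, the alkynyl carbon adds to C2 to give a lithium aza-enolate, and loss of LiF restores the arene as 12, after which the Grignard reagent 10 repeats the same addition–elimination at C4 with loss of methoxide. The closest known reaction type is the Meyers oxazoline-activated aromatic substitution, in which aryl, alkyl and vinyl Grignard or organolithium reagents displace an ortho fluoride or methoxide, twice in succession if wished; the acetylide as nucleophile is the untested part, and the irreversible loss of fluoride from the strongly polarised C–F carbon is what should carry a nucleophile of such low basicity. No ring closes and no stereocentre forms. The step needs site selectivity, which rests on fluoride leaving much faster than methoxide in this mechanism: a near-stoichiometric amount of acetylide should take C2 only, its rod-like sp carbon fitting the position next to the C1 methyl, and the aryl Grignard reagent, added only once an aliquot shows no aryl fluoride, meets nothing but the methoxide at the open C4. The alkyne is used in slight excess over n-BuLi so that no butyllithium is left to attack the fluoride, and the 4,4-dimethyl groups keep both nucleophiles away from the C=N carbon.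

Step 5
Reactants: 13 2-{6-(4-methoxyphenyl)-2-[(4-methoxyphenyl)ethynyl]-3-methylphenyl}-4,4-dimethyl-4,5-dihydrooxazole
Product: 16 6-(4-methoxyphenyl)-2-[(4-methoxyphenyl)ethynyl]-3-methylbenzaldehyde, via N-methyloxazolinium triflate 14 (not isolated), via N-methyloxazolidine 15 (not isolated)
Conditions: MeOTf, CH2Cl2, rt; NaBH4, THF/MeOH, 0 °C; (CO2H)2, THF/H2O, rt
Reagents that add atoms: water, O
Why: This is the Meyers unmasking of an aryl oxazoline, in which N-methylation turns the C=N into an iminium that NaBH4 reduces to the racemic aminal 15, and mild aqueous acid then hydrolyses the aminal to the aldehyde without touching the diaryl alkyne or the aryl methyl ethers.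

Step 6
Reactants: 16 6-(4-methoxyphenyl)-2-[(4-methoxyphenyl)ethynyl]-3-methylbenzaldehyde; 10 4-methoxyphenylmagnesium bromide
Product: 17 (4-methoxyphenyl){6-(4-methoxyphenyl)-2-[(4-methoxyphenyl)ethynyl]-3-methylphenyl}methanol (racemic)
Conditions: 10, THF, 0 °C → rt; H2O
Reagents that add atoms: none
Why: Grignard addition to an aromatic aldehyde should be fast even with two ortho substituents, and the new carbinol carbon is formed racemic and loses its stereogenicity in step 7.

Step 7
Reactants: 17 (4-methoxyphenyl){6-(4-methoxyphenyl)-2-[(4-methoxyphenyl)ethynyl]-3-methylphenyl}methanol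
Product: 18 (4-methoxyphenyl){6-(4-methoxyphenyl)-2-[(4-methoxyphenyl)ethynyl]-3-methylphenyl}methanone
Conditions: Dess–Martin periodinane, CH2Cl2, rt
Reagents that add atoms: none
Why: Dess–Martin oxidation of a secondary diaryl carbinol runs at room temperature under nearly neutral conditions and should leave the alkyne and the electron-rich rings alone.

Step 8
Reactants: 18 (4-methoxyphenyl){6-(4-methoxyphenyl)-2-[(4-methoxyphenyl)ethynyl]-3-methylphenyl}methanone; 19 4-bromoanisole
Product: 21 bis(4-methoxyphenyl){6-(4-methoxyphenyl)-2-[(4-methoxyphenyl)ethynyl]-3-methylphenyl}methanol, via 4-methoxyphenyllithium 20 (not isolated)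
Conditions: 19, n-BuLi, THF, −78 °C; then 18, −78 → 0 °C; H2O
Reagents that add atoms: none
Why: Bromine–lithium exchange followed by 1,2-addition of the aryllithium to a non-enolisable diaryl ketone should succeed because the small, reactive organolithium can reach a carbonyl lying between two ortho substituents.

Step 9
Reactants: 21 bis(4-methoxyphenyl){6-(4-methoxyphenyl)-2-[(4-methoxyphenyl)ethynyl]-3-methylphenyl}methanol
Product: 22 Selaginellin U, 4-[(4-hydroxyphenyl){6-(4-hydroxyphenyl)-2-[(4-hydroxyphenyl)ethynyl]-3-methylphenyl}methylidene]cyclohexa-2,5-dien-1-one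
Conditions: BBr3, CH2Cl2, −78 °C → rt; H2O
Reagents that add atoms: none
Why: Lewis-acid ether cleavage with BBr3 should free the four phenols, and the carbinol flanked by two 4-hydroxyphenyl groups ionises and loses a phenolic proton on aqueous work-up to give the quinone methide, a dehydration typical of 4-hydroxytrityl alcohols.

**Compound list**
1 | 3-fluoro-4-methylanisole (2-fluoro-4-methoxy-1-methylbenzene) | COc1ccc(C)c(F)c1 | starting material
2 | 2-fluoro-6-methoxy-3-methylphenyllithium | COc1ccc(C)c(F)c1[Li] | intermediate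
3 | 2-fluoro-6-methoxy-3-methylbenzoic acid | COc1ccc(C)c(F)c1C(=O)O | intermediate
4 | 2-amino-2-methylpropan-1-ol | CC(C)(N)CO | starting material
5 | 2-fluoro-6-methoxy-3-methylbenzoyl chloride | COc1ccc(C)c(F)c1C(=O)Cl | intermediate
6 | 2-fluoro-N-(1-hydroxy-2-methylpropan-2-yl)-6-methoxy-3-methylbenzamide | COc1ccc(C)c(F)c1C(=O)NC(C)(C)CO | intermediate
7 | 2-(2-fluoro-6-methoxy-3-methylphenyl)-4,4-dimethyl-4,5-dihydrooxazol-3-ium chloride | COc1ccc(C)c(F)c1C1=[NH+]C(C)(C)CO1.[Cl-] | intermediate
8 | 2-(2-fluoro-6-methoxy-3-methylphenyl)-4,4-dimethyl-4,5-dihydrooxazole | COc1ccc(C)c(F)c1C1=NC(C)(C)CO1 | intermediate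
9 | 4-ethynylanisole (1-ethynyl-4-methoxybenzene) | C#Cc1ccc(OC)cc1 | starting material
10 | 4-methoxyphenylmagnesium bromide | COc1ccc([Mg]Br)cc1 | starting material
11 | lithium (4-methoxyphenyl)acetylide | [Li]C#Cc1ccc(OC)cc1 | intermediate
12 | 2-{6-methoxy-2-[(4-methoxyphenyl)ethynyl]-3-methylphenyl}-4,4-dimethyl-4,5-dihydrooxazole | COc1ccc(cc1)C#Cc1c(C)ccc(OC)c1C1=NC(C)(C)CO1 | intermediate
13 | 2-{6-(4-methoxyphenyl)-2-[(4-methoxyphenyl)ethynyl]-3-methylphenyl}-4,4-dimethyl-4,5-dihydrooxazole | COc1ccc(cc1)C#Cc1c(C)ccc(-c2ccc(OC)cc2)c1C1=NC(C)(C)CO1 | intermediate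
14 | 2-{6-(4-methoxyphenyl)-2-[(4-methoxyphenyl)ethynyl]-3-methylphenyl}-3,4,4-trimethyl-4,5-dihydrooxazol-3-ium trifluoromethanesulfonate | COc1ccc(cc1)C#Cc1c(C)ccc(-c2ccc(OC)cc2)c1C1=[N+](C)C(C)(C)CO1.[O-]S(=O)(=O)C(F)(F)F | intermediate
15 | 2-{6-(4-methoxyphenyl)-2-[(4-methoxyphenyl)ethynyl]-3-methylphenyl}-3,4,4-trimethyloxazolidine (racemic at C2 of the oxazolidine) | COc1ccc(cc1)C#Cc1c(C)ccc(-c2ccc(OC)cc2)c1C1N(C)C(C)(C)CO1 | intermediate
16 | 6-(4-methoxyphenyl)-2-[(4-methoxyphenyl)ethynyl]-3-methylbenzaldehyde | COc1ccc(cc1)C#Cc1c(C)ccc(-c2ccc(OC)cc2)c1C=O | intermediate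
17 | (4-methoxyphenyl){6-(4-methoxyphenyl)-2-[(4-methoxyphenyl)ethynyl]-3-methylphenyl}methanol (racemic) | COc1ccc(cc1)C#Cc1c(C)ccc(-c2ccc(OC)cc2)c1C(O)c1ccc(OC)cc1 | intermediate
18 | (4-methoxyphenyl){6-(4-methoxyphenyl)-2-[(4-methoxyphenyl)ethynyl]-3-methylphenyl}methanone | COc1ccc(cc1)C#Cc1c(C)ccc(-c2ccc(OC)cc2)c1C(=O)c1ccc(OC)cc1 | intermediate
19 | 4-bromoanisole | COc1ccc(Br)cc1 | starting material
20 | 4-methoxyphenyllithium | COc1ccc([Li])cc1 | intermediate
21 | bis(4-methoxyphenyl){6-(4-methoxyphenyl)-2-[(4-methoxyphenyl)ethynyl]-3-methylphenyl}methanol | COc1ccc(cc1)C#Cc1c(C)ccc(-c2ccc(OC)cc2)c1C(O)(c1ccc(OC)cc1)c1ccc(OC)cc1 | intermediate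
22 | Selaginellin U, 4-[(4-hydroxyphenyl){6-(4-hydroxyphenyl)-2-[(4-hydroxyphenyl)ethynyl]-3-methylphenyl}methylidene]cyclohexa-2,5-dien-1-one | Cc1ccc(-c2ccc(O)cc2)c(C(=C2C=CC(=O)C=C2)c2ccc(O)cc2)c1C#Cc1ccc(O)cc1 | target

**Count and risks**
Total step count: 9. Longest linear sequence: 9 steps (1 to 22); compounds 4, 9, 10 and 19 are bought.

Step 4. The acetylide may add too slowly to the fluorine-bearing carbon, or the two substitutions may lose their order (acetylide displacing methoxide, or the Grignard reagent displacing fluoride that is left over). The fallback sets out from 8, comes back at 13, and makes each bond by a reaction type with direct precedent. Vinylmagnesium bromide (THF, 0 °C → rt) should displace the fluoride of 8 in an ordinary Meyers substitution to give 2-(2-ethenyl-6-methoxy-3-methylphenyl)-4,4-dimethyl-4,5-dihydrooxazole F1. Grignard reagent 10 (THF, reflux) then displaces the methoxide to give 2-[2-ethenyl-6-(4-methoxyphenyl)-3-methylphenyl]-4,4-dimethyl-4,5-dihydrooxazole F2. Lemieux–Johnson cleavage (cat. OsO4, NaIO4, 2,6-lutidine, dioxane/H2O) turns the vinyl group into 2-(4,4-dimethyl-4,5-dihydrooxazol-2-yl)-3-(4-methoxyphenyl)-6-methylbenzaldehyde F3. The Ohira–Bestmann reagent (K2CO3, MeOH) homologates this to the terminal alkyne 2-[2-ethynyl-6-(4-methoxyphenyl)-3-methylphenyl]-4,4-dimethyl-4,5-dihydrooxazole F4. Sonogashira coupling of F4 with 4-iodoanisole (PdCl2(PPh3)2, CuI, Et3N, 50 °C) rejoins the route at 13.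

Step 5. N-Methylation of a nitrogen shielded by two ortho substituents may stay incomplete, so that unchanged oxazoline is carried through the reduction and hydrolysis. The fallback sets out from 13, comes back at 16, and opens the ring by hydrolysis instead of alkylation. TFA, H2O and Na2SO4 in THF should open the protonated oxazoline to 2-amino-2-methylpropyl 6-(4-methoxyphenyl)-2-[(4-methoxyphenyl)ethynyl]-3-methylbenzoate F5, obtained as its trifluoroacetate salt. Ac2O/pyridine caps the amine as 2-acetamido-2-methylpropyl 6-(4-methoxyphenyl)-2-[(4-methoxyphenyl)ethynyl]-3-methylbenzoate F6, so that neither re-closure nor acyl migration to nitrogen can occur. LiAlH4 (THF, 0 °C) reduces the ester to {6-(4-methoxyphenyl)-2-[(4-methoxyphenyl)ethynyl]-3-methylphenyl}methanol F7, and Dess–Martin oxidation of F7 gives 16.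

Step 9. The trityl cation formed from the carbinol persists in the BBr3 medium next to the alkyne and ring B and may cyclise onto either (Friedel–Crafts closure to a fluorene, or attack on the triple bond) before all four ethers are cleaved. The fallback sets out from 18, comes back at 22, and changes the protecting groups before the carbinol exists. BBr3 (CH2Cl2, −78 → 0 °C) on ketone 18, where no such cation can form, should give (4-hydroxyphenyl){6-(4-hydroxyphenyl)-2-[(4-hydroxyphenyl)ethynyl]-3-methylphenyl}methanone F8. TBSCl/imidazole (DMF, rt) converts it into its tris(tert-butyldimethylsilyl) ether F9. [4-(tert-Butyldimethylsilyloxy)phenyl]lithium F10, made from (4-bromophenoxy)(tert-butyl)dimethylsilane and n-BuLi in THF at −78 °C, adds to F9 to give the tetrakis(tert-butyldimethylsilyl) ether of the triarylcarbinol F11. Bu4NF buffered with AcOH (THF, 0 °C) removes the four silyl groups to give bis(4-hydroxyphenyl){6-(4-hydroxyphenyl)-2-[(4-hydroxyphenyl)ethynyl]-3-methylphenyl}methanol F12, which should lose water on work-up with dilute aqueous HCl to give 22.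

**Further compounds**
F1 | step 4 | 2-(2-ethenyl-6-methoxy-3-methylphenyl)-4,4-dimethyl-4,5-dihydrooxazole | COc1ccc(C)c(C=C)c1C1=NC(C)(C)CO1
F2 | step 4 | 2-[2-ethenyl-6-(4-methoxyphenyl)-3-methylphenyl]-4,4-dimethyl-4,5-dihydrooxazole | COc1ccc(cc1)-c1ccc(C)c(C=C)c1C1=NC(C)(C)CO1
F3 | step 4 | 2-(4,4-dimethyl-4,5-dihydrooxazol-2-yl)-3-(4-methoxyphenyl)-6-methylbenzaldehyde | COc1ccc(cc1)-c1ccc(C)c(C=O)c1C1=NC(C)(C)CO1
F4 | step 4 | 2-[2-ethynyl-6-(4-methoxyphenyl)-3-methylphenyl]-4,4-dimethyl-4,5-dihydrooxazole | COc1ccc(cc1)-c1ccc(C)c(C#C)c1C1=NC(C)(C)CO1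
F5 | step 5 | 2-amino-2-methylpropyl 6-(4-methoxyphenyl)-2-[(4-methoxyphenyl)ethynyl]-3-methylbenzoate | COc1ccc(cc1)C#Cc1c(C)ccc(-c2ccc(OC)cc2)c1C(=O)OCC(C)(C)N
F6 | step 5 | 2-acetamido-2-methylpropyl 6-(4-methoxyphenyl)-2-[(4-methoxyphenyl)ethynyl]-3-methylbenzoate | COc1ccc(cc1)C#Cc1c(C)ccc(-c2ccc(OC)cc2)c1C(=O)OCC(C)(C)NC(C)=O
F7 | step 5 | {6-(4-methoxyphenyl)-2-[(4-methoxyphenyl)ethynyl]-3-methylphenyl}methanol | COc1ccc(cc1)C#Cc1c(C)ccc(-c2ccc(OC)cc2)c1CO
F8 | step 9 | (4-hydroxyphenyl){6-(4-hydroxyphenyl)-2-[(4-hydroxyphenyl)ethynyl]-3-methylphenyl}methanone | Cc1ccc(-c2ccc(O)cc2)c(C(=O)c2ccc(O)cc2)c1C#Cc1ccc(O)cc1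
F9 | step 9 | [4-(tert-butyldimethylsilyloxy)phenyl]{6-[4-(tert-butyldimethylsilyloxy)phenyl]-2-{[4-(tert-butyldimethylsilyloxy)phenyl]ethynyl}-3-methylphenyl}methanone | Cc1ccc(-c2ccc(O[Si](C)(C)C(C)(C)C)cc2)c(C(=O)c2ccc(O[Si](C)(C)C(C)(C)C)cc2)c1C#Cc1ccc(O[Si](C)(C)C(C)(C)C)cc1
F10 | step 9 | [4-(tert-butyldimethylsilyloxy)phenyl]lithium | [Li]c1ccc(O[Si](C)(C)C(C)(C)C)cc1
F11 | step 9 | bis[4-(tert-butyldimethylsilyloxy)phenyl]{6-[4-(tert-butyldimethylsilyloxy)phenyl]-2-{[4-(tert-butyldimethylsilyloxy)phenyl]ethynyl}-3-methylphenyl}methanol | Cc1ccc(-c2ccc(O[Si](C)(C)C(C)(C)C)cc2)c(C(O)(c2ccc(O[Si](C)(C)C(C)(C)C)cc2)c2ccc(O[Si](C)(C)C(C)(C)C)cc2)c1C#Cc1ccc(O[Si](C)(C)C(C)(C)C)cc1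
F12 | step 9 | bis(4-hydroxyphenyl){6-(4-hydroxyphenyl)-2-[(4-hydroxyphenyl)ethynyl]-3-methylphenyl}methanol | Cc1ccc(-c2ccc(O)cc2)c(C(O)(c2ccc(O)cc2)c2ccc(O)cc2)c1C#Cc1ccc(O)cc1
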